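The earlier runs and the new flask are calculated for substances that don't exist.

The time asked for, 4.0 min, lay past the last reading of both earlier runs, so I had to reckon forward from them.

| flask | substrate | partner | remark | time |
|---|---|---|---|---|
| blue | 0.010 M | 0.040 M | run made earlier |  |
| red | 0.015 M | 0.040 M | run made earlier |  |
| flask | 0.020 M | 0.0400 M |  | 4.0 min |

| run | time / min | single product / % | double product / % | substrate / % |
|---|---|---|---|---|
| blue | 0.667 | 14.4 | 5.6 | 79.0 |
| blue | 1.33 | 17.0 | 13.0 | 61.9 |
| blue | 2.00 | 15.3 | 17.7 | 50.8 |
| blue | 2.50 | 13.2 | 21.6 | 42.8 |
| red | 0.333 | 9.1 | 2.0 | 88.4 |
| red | 0.833 | 14.6 | 6.1 | 74.6 |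
| red | 1.50 | 15.7 | 13.4 | 59.1 |
| red | 2.50 | 13.3 | 19.8 | 45.8 |

(readings scatter by 0.5 percentage points)

- the analysis behind the earlier runs scatters by 0.5 percentage points, standard deviation

- equivalents of partner to substrate, everything else as given, that leave most single product at 4.0 min
- the amount of single product then, in percent of the substrate charged
- the amount of single product with the amounts as given

I read one thing down the blue table. Substrate lost that stood as single product had taken one partner, and I guessed two each for the double product and the unseen gap. The first row then gave 1.31 partner per substrate lost, and the last row gave 1.77, the partner cost. The last red row gave 1.75.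

The flask held twice as much partner as substrate, so a cost near two would take much of it. The mean blue partner, taken through the cost, gave a rate constant of 9.72 M⁻¹ min⁻¹.

My first round held partner at its charge, the pseudo-first-order shortcut, and left 21.1 % of the substrate. Putting that loss back through the cost lowered the mean partner and left 36.3 %, and one more round left 32.7 %. I took the middle of the two, 34.5 %. Carrying on the blue fall of single product between its last two rows down to that substrate gave me 11.0 %.

The forecast put the flask higher, at 12.2 %, and the best at 15.9 % with 0.93 equiv: “Partner then limits the flask.”

The simulation gave 9.58 % of single product, and a best of 10.5 % at 1.29 equiv.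

    substrate + partner → single product (k = 0.161 M⁻¹ s⁻¹)
    partner + single product → double product (k = 0.441 M⁻¹ s⁻¹)
    partner + double product → tris adduct (k = 0.177 M⁻¹ s⁻¹)
    single product → decomposed reagent (k = 0.00653 s⁻¹)
    partner → decomposition product (k = 1.72 × 10⁻⁵ s⁻¹)

In the flask, single product was made 1.07 times as fast as it was used up at 1.13 min. By 4.00 min that ratio was 0.737, below one, with 36 % of the substrate left. The flask had used 1.77 partner per substrate lost, with 43 % of its partner left, and my cost had been 1.77. A neighbour flask charged with 0.068 M of partner should have kept 56.8 % of its partner at that cost, given the substrate it lost, but it kept 48 %, a cost of 2.15.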